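Ring B of the target (O1–C2–C3–C3a–C7a, benzofuran numbering) ties the quaternary carbon C3a and the enol oxygen on C7a of the dearomatised acylphloroglucinol ring A together through the two-carbon bridge C3–C2. This C,O-1,3 pattern is read as the imprint of a but-2-ene-1,4-diyl bis-electrophile. One asymmetric palladium-catalysed allylation cascade on flat, symmetric deoxyhumulone (isovalerylphloroglucinol carrying two C-prenyl groups) should form C3a–C3 and O1–C2, dearomatise ring A, close ring B, set both stereocentres and leave a vinyl group on C2. A chemoselective Wacker oxidation and a methyl addition then convert that vinyl group into the tertiary carbinol.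

Key step: step 4

Assumption: the (R,R) antipode of the ligand is taken to lead to the (2S,3aS) series (both antipodes are commercial, so the opposite sense of induction would only mean using the (S,S) ligand); enolised tricarbonyl compounds are drawn in the tautomeric form of the target, and 8 is drawn as its E isomer, since E and Z isomers ionise to the same equilibrating allyl complex.

Step 1
Reactants: 1 phloroglucinol; 2 isovaleryl chloride (3-methylbutanoyl chloride)
Product: 3 phlorisovalerophenone [1-(2,4,6-trihydroxyphenyl)-3-methylbutan-1-one]
Conditions: AlCl3 (3.5 equiv), CH2Cl2–PhNO2, 0 → 40 °C; then ice/aq. HCl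
Reagents that add atoms: none
Why: Friedel–Crafts acylation of this very electron-rich arene stops after one acyl group, because the aryl ketone formed is deactivated and held as an aluminium chelate until the acidic work-up.

Step 2
Reactants: 3 phlorisovalerophenone; 4 prenyl bromide (1-bromo-3-methylbut-2-ene, 2.0 equiv)
Product: 5 deoxyhumulone [3-methyl-1-[2,4,6-trihydroxy-3,5-bis(3-methylbut-2-en-1-yl)phenyl]butan-1-one]
Conditions: KOH (2.0 equiv), degassed H2O, 0 °C, Ar; then aq. HCl; product stored under Ar
Reagents that add atoms: none
Why: Double C-alkylation (SN2) of the ambident phloroglucinolate, run in water where hydrogen bonding blocks the oxygens and the soft allylic bromide is taken up by the two free ring carbons, is the established entry to deoxy-α-acids, and two equivalents each of base and 4 at 0 °C hold back a third, dearomatising prenylation.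

Step 3
Reactants: 6 (Z)-but-2-ene-1,4-diol
Product: 7 dimethyl (2Z)-but-2-ene-1,4-diyl biscarbonate
Conditions: ClCO2Me (2.5 equiv), pyridine (3 equiv), CH2Cl2, 0 °C → rt
Reagents that add atoms: methyl chloroformate, COC(=O)Cl
Why: Twofold O-acylation of the primary allylic alcohols by the chloroformate (carbonate formation with pyridine as base and acyl-transfer catalyst) does not touch the Z alkene.

Step 4
Reactants: 5 deoxyhumulone; 7 dimethyl (2Z)-but-2-ene-1,4-diyl biscarbonate
Product: 9 (2S,3aS)-2-ethenyl-6-hydroxy-5-(3-methylbutanoyl)-3a,7-bis(3-methylbut-2-en-1-yl)-3,3a-dihydro-1-benzofuran-4(2H)-one, via C-allylated dienone carbonate 8 (not isolated)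
Conditions: Pd2(dba)3·CHCl3 (2.5 mol %), (R,R)-DACH-phenyl ligand [N,N'-((1R,2R)-cyclohexane-1,2-diyl)bis(2-(diphenylphosphanyl)benzamide)] (7.5 mol %), 7 (1.05 equiv, slow addition), degassed CH2Cl2, 0 °C → rt, Ar, no external base; quenched as soon as 5 and 8 are consumed, work-up below 30 °C
Reagents that add atoms: none
Why: Proposed new method: zerovalent palladium ionises one carbonate of 7 with loss of CO2 and methoxide, which deprotonates 5, and the phloroglucinolate attacks the unsubstituted allyl terminus through a prenyl-bearing ring carbon, so that C3a–C3 forms irreversibly and ring A is dearomatised to 8, while any aryl allyl ether formed on the way is re-ionised and recycled. Ionisation of the remaining carbonate of 8 gives a tethered allyl complex whose internal terminus is captured by the oxygen on C7a in a 5-exo closure (O1–C2) that completes ring B and leaves the vinyl group. The closest known reaction types are the Tsuji–Trost C- then O-allylation of cyclic 1,3-diketones by but-2-ene-1,4-diyl dicarbonates, which gives 2-vinyl-2,3-dihydrofurans, and the palladium-catalysed allylic dearomatisation of phenols and acylphloroglucinols; their enantioselective merger on this substrate class has not been shown. C3a is controlled by the chiral pocket of the ligand alone: the two prenylated carbons of 5 are interchanged by its twofold axis and are therefore equivalent, so that only the two enantiotopic faces of the flat nucleophile have to be told apart. C2 is controlled in the closure, where π–σ–π exchange of the diastereomeric allyl complexes is faster than C–O bond formation and lets the ligand, reinforced by the substrate's preference to place the vinyl group anti to the C3a prenyl group, select the trans isomer. The step needs the C7a oxygen to win over the C4 oxygen and over carbon C7, which is secured because the C4 oxygen is locked in a hydrogen-bonded chelate with the acyl carbonyl and closure at C7a alone preserves the enolised β-triketone, whereas attack by C7 would give up this conjugation for a bridged bicyclo[3.2.1]octane; since the C2–O1 bond stays allylic and can re-ionise, low temperature and a prompt quench are part of the design.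

Step 5
Reactants: 9 (2S,3aS)-2-ethenyl dihydrobenzofuranone
Product: 10 (2S,3aS)-2-acetyl-6-hydroxy-5-(3-methylbutanoyl)-3a,7-bis(3-methylbut-2-en-1-yl)-3,3a-dihydro-1-benzofuran-4(2H)-one
Conditions: PdCl2 (15 mol %), CuCl (50 mol %), O2 (1 atm), DMF–H2O 7:1, rt; then aq. citric acid/EDTA wash
Reagents that add atoms: water, O
Why: Tsuji–Wacker oxidation: divalent palladium binds the only monosubstituted alkene, water attacks its internal carbon (Markovnikov hydroxypalladation) and β-hydride elimination with tautomerisation gives the methyl ketone, while the trisubstituted prenyl alkenes coordinate too weakly to compete, the weakly basic vinylogous-ester oxygen O1 offers little chelation toward aldehyde formation, and the mildly acidic medium leaves C2 and C3a untouched.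

Step 6
Reactants: 10 (2S,3aS)-2-acetyl dihydrobenzofuranone
Product: 11 (2S,3aS)-6-hydroxy-2-(2-hydroxypropan-2-yl)-5-(3-methylbutanoyl)-3a,7-bis(3-methylbut-2-en-1-yl)-3,3a-dihydro-1-benzofuran-4(2H)-one (target)
Conditions: CeCl3 (anhydrous, 4 equiv), MeMgBr (4 equiv), THF, −78 °C; then H2O/aq. NH4Cl
Reagents that add atoms: methylmagnesium bromide, C[Mg]Br
Why: In this organocerium 1,2-addition the first equivalent of reagent deprotonates the acidic C6 enol and turns the whole tricarbonyl/vinylogous-ester array of ring A into an unreactive delocalised enolate, after which the oxophilic, weakly basic reagent adds to the only electrophilic carbonyl left, the methyl ketone, without enolising it, so that C2 keeps its configuration and no new stereocentre arises because the two methyl groups are identical.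

Compound list
1 | phloroglucinol | Oc1cc(O)cc(O)c1 | starting material
2 | isovaleryl chloride (3-methylbutanoyl chloride) | CC(C)CC(Cl)=O | starting material
3 | phlorisovalerophenone, 1-(2,4,6-trihydroxyphenyl)-3-methylbutan-1-one | CC(C)CC(=O)c1c(O)cc(O)cc1O | intermediate
4 | prenyl bromide | CC(C)=CCBr | starting material
5 | deoxyhumulone | CC(C)CC(=O)c1c(O)c(CC=C(C)C)c(O)c(CC=C(C)C)c1O | intermediate
6 | (Z)-but-2-ene-1,4-diol | OC/C=C\CO | starting material
7 | dimethyl (2Z)-but-2-ene-1,4-diyl biscarbonate | COC(=O)OC/C=C\COC(=O)OC | intermediate
8 | methyl (2E)-4-[(1R)-2,4-dihydroxy-5-(3-methylbutanoyl)-1,3-bis(3-methylbut-2-en-1-yl)-6-oxocyclohexa-2,4-dien-1-yl]but-2-en-1-yl carbonate (C-allylated dienone carbonate, not isolated) | CC(C)=CCC1=C(O)[C@](CC=C(C)C)(C/C=C/COC(=O)OC)C(=O)C(C(=O)CC(C)C)=C1O | intermediate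
9 | (2S,3aS)-2-ethenyl-6-hydroxy-5-(3-methylbutanoyl)-3a,7-bis(3-methylbut-2-en-1-yl)-3,3a-dihydro-1-benzofuran-4(2H)-one | CC(C)=CCC1=C2O[C@H](C=C)C[C@]2(CC=C(C)C)C(=O)C(C(=O)CC(C)C)=C1O | intermediate
10 | (2S,3aS)-2-acetyl-6-hydroxy-5-(3-methylbutanoyl)-3a,7-bis(3-methylbut-2-en-1-yl)-3,3a-dihydro-1-benzofuran-4(2H)-one | CC(C)=CCC1=C2O[C@H](C(C)=O)C[C@]2(CC=C(C)C)C(=O)C(C(=O)CC(C)C)=C1O | intermediate
11 | (2S,3aS)-6-hydroxy-2-(2-hydroxypropan-2-yl)-5-(3-methylbutanoyl)-3a,7-bis(3-methylbut-2-en-1-yl)-3,3a-dihydro-1-benzofuran-4(2H)-one | CC(C)=CCC1=C2O[C@H](C(C)(C)O)C[C@]2(CC=C(C)C)C(=O)C(C(=O)CC(C)C)=C1O | target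

Total step count: 6. Longest linear sequence: 5 (steps 1, 2, 4, 5, 6); step 3 is a one-step side branch.

Steps most likely to fail

**1. Step 4 (labelled step).**
- Facial discrimination of a flat nucleophile that sits far from the ligand may be weak.
- Closure may run through the chelated oxygen or through carbon C7.
- Re-ionisation of the allylic C2–O1 bond may erode C2 or drain the material toward irreversible C-allylation.
- One C4 unit may bridge two arenes.
- The allyl vinyl ether array C7=C7a–O1–C2–CH=CH2 may undergo a Claisen-type ring expansion if warmed.
- Fallback (known chemistry, from 5 back to 9): the annulation is run without metal and without asymmetric induction.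
  - Allylic bromides alkylate the potassium salt of 5 at a prenyl-bearing carbon, which is how β-acids are made. An excess of (E)-1,4-dibromobut-2-ene (aq. KOH, 0 °C) should therefore give the racemic 4-bromobut-2-enyl dienone F1.
  - K2CO3 in acetone then closes ring B by intramolecular SN2′ O-alkylation. This is the classical way from cyclic 1,3-diketones and this dibromide to 2-vinyl-2,3-dihydrofurans.
  - The trans racemate, that is 9 together with its mirror image ent-9 F2, is purified by chromatography. It is then split by preparative HPLC on a polysaccharide-based chiral stationary phase, and 9 re-enters at step 5.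

**2. Step 5.**
- The acidic β-triketone may sequester palladium and copper as chelates.
- The C6 enol may add to the neighbouring C7 prenyl group under activation by divalent palladium (oxidative cyclisation).
- Water may attack the terminal carbon because of the electron-withdrawing allylic oxygen.
- The enol may autoxidise under copper and oxygen.
- Fallback (from 9 back to 11): the enol is masked before any oxidation.
  - Me3SiCHN2 (iPr2NEt, MeCN–MeOH, 0 °C) gives the 6-O-methyl ether of 9 F3. The regiochemistry of O-methylation is of no consequence, since the ether is removed at the end.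
  - The neutral substrate is oxidised by the peroxide-driven Wacker variant. It uses PdCl2(quinox)/AgSbF6 (quinox = 2-(4,5-dihydro-1,3-oxazol-2-yl)quinoline) with aqueous tBuOOH in CH2Cl2, and its regiochemistry is set by the catalyst and not by the allylic heteroatom. This gives the masked methyl ketone F4.
  - MeMgBr/CeCl3 (THF, −78 °C) gives the masked carbinol F5.
  - Krapcho-type nucleophilic demethylation of the vinylogous ester (LiCl, DMSO, 120 °C) releases 11.

**3. Step 2.**
- The alkylation may spread statistically over mono-, di- and tri-prenylation.
- O-alkylation may compete.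
- The electron-rich product may autoxidise during work-up.
- Fallback (from 3 back to 5): the anionic alkylation is replaced by an acid-catalysed Friedel–Crafts allylation of the neutral phenol with 2-methylbut-3-en-2-ol and BF3·OEt2 in dioxane at rt. No phenolate is present, so geminal, dearomatising alkylation is shut off. No new compound is passed on the way.

Further compounds
F1 | step 4 | rac-6-[(2E)-4-bromobut-2-en-1-yl]-3,5-dihydroxy-2-(3-methylbutanoyl)-4,6-bis(3-methylbut-2-en-1-yl)cyclohexa-2,4-dien-1-one | CC(C)=CCC1=C(O)C(CC=C(C)C)(C/C=C/CBr)C(=O)C(C(=O)CC(C)C)=C1O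
F2 | step 4 | ent-9, (2R,3aR)-2-ethenyl-6-hydroxy-5-(3-methylbutanoyl)-3a,7-bis(3-methylbut-2-en-1-yl)-3,3a-dihydro-1-benzofuran-4(2H)-one | CC(C)=CCC1=C2O[C@@H](C=C)C[C@@]2(CC=C(C)C)C(=O)C(C(=O)CC(C)C)=C1O
F3 | step 5 | (2S,3aS)-2-ethenyl-6-methoxy-5-(3-methylbutanoyl)-3a,7-bis(3-methylbut-2-en-1-yl)-3,3a-dihydro-1-benzofuran-4(2H)-one | CC(C)=CCC1=C2O[C@H](C=C)C[C@]2(CC=C(C)C)C(=O)C(C(=O)CC(C)C)=C1OC
F4 | step 5 | (2S,3aS)-2-acetyl-6-methoxy-5-(3-methylbutanoyl)-3a,7-bis(3-methylbut-2-en-1-yl)-3,3a-dihydro-1-benzofuran-4(2H)-one | CC(C)=CCC1=C2O[C@H](C(C)=O)C[C@]2(CC=C(C)C)C(=O)C(C(=O)CC(C)C)=C1OC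
F5 | step 5 | (2S,3aS)-2-(2-hydroxypropan-2-yl)-6-methoxy-5-(3-methylbutanoyl)-3a,7-bis(3-methylbut-2-en-1-yl)-3,3a-dihydro-1-benzofuran-4(2H)-one | CC(C)=CCC1=C2O[C@H](C(C)(C)O)C[C@]2(CC=C(C)C)C(=O)C(C(=O)CC(C)C)=C1OC
F0 | step 2 | none | none
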